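**Strategy**

Everything rests on the syn-1,3-diol C4(OH)–C5H2–C6(OH) of the hexane chain, whose C6 sits on C4 of the 2,4-disubstituted oxazole ring. The C5–C6 bond is forged by an Ipc-boron aldol reaction between a methyl ketone that already carries the fatty ester at C2 and a MOM ether at C3, and the non-enolisable bis-oxazole aldehyde; hydride reduction of the boron aldolate in the same flask then sets C4. One operation thus unites both halves and creates the C6 and C4 carbinol centres. The ketone comes from Brown alkoxyallylboration of acetaldehyde, esterification and Wacker oxidation; the aldehyde from a Negishi coupling and partial ester reduction.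

Key step: step 6

Remark: the acyl group is read as 14-methylpentadecanoyl, and compounds 1, 2, 6, 7 and 10 are taken as catalogue compounds; chain atoms are numbered as in the hexan-2-yl ester (C1 methyl, C2 acyloxy, C6 on the oxazole).

**Route**

Step 1
Reactants: 1 5-(chloromethyl)-1,3-oxazole; 2 ethyl 2-chloro-1,3-oxazole-4-carboxylate
Product: 4 ethyl 2-(1,3-oxazol-5-ylmethyl)-1,3-oxazole-4-carboxylate, via benzylic zinc chloride 3 (not isolated)
Conditions: Zn dust, LiCl, THF, 25 °C; then 2, Pd(OAc)2 (cat.), SPhos, THF, 25 °C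
Reagents that add atoms: none
Why: LiCl-assisted zinc insertion into the heterobenzylic C–Cl bond gives 3, which undergoes Negishi coupling after oxidative addition of zerovalent palladium into the activated C2–Cl bond of 2; the organozinc tolerates the ester and the oxazole C–H bonds, and no stereocenter is involved.

Step 2
Reactants: 4 ethyl 2-(1,3-oxazol-5-ylmethyl)-1,3-oxazole-4-carboxylate
Product: 5 2-(1,3-oxazol-5-ylmethyl)-1,3-oxazole-4-carbaldehyde
Conditions: i-Bu2AlH, CH2Cl2, −78 °C; aq. potassium sodium tartrate work-up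
Reagents that add atoms: none
Why: Partial ester reduction; the aluminium hemiacetal of the electron-poor oxazole-4-carboxylate should persist at −78 °C and release the aldehyde only on work-up, and the non-basic hydride leaves the acidic CH2 between the two rings alone.

Step 3
Reactants: 6 allyl methoxymethyl ether; 7 acetaldehyde
Product: 9 (2S,3S)-3-(methoxymethoxy)pent-4-en-2-ol, via allylborane 8 (not isolated)
Conditions: s-BuLi, THF, −78 °C; (+)-Ipc2BOMe [from (−)-α-pinene]; BF3·OEt2; 7, −78 °C; then NaOH, H2O2, 0 °C to rt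
Reagents that add atoms: none
Why: Brown alkoxyallylboration; the chelated (Z)-alkoxyallyl anion gives (Z)-borane 8, whose chair transition state translates the (Z) geometry into the syn C2/C3 relationship, while the Ipc ligands from (−)-α-pinene direct attack to the Re face of acetaldehyde and so set (2S,3S), with the two oxygens differentiated from the outset.

Step 4
Reactants: 9 (2S,3S)-3-(methoxymethoxy)pent-4-en-2-ol; 10 14-methylpentadecanoic acid
Product: 11 (2S,3S)-3-(methoxymethoxy)pent-4-en-2-yl 14-methylpentadecanoate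
Conditions: EDC·HCl, DMAP, CH2Cl2, 0 °C to rt
Reagents that add atoms: none
Why: Steglich esterification of the only free hydroxyl; the C–O bond at C2 is not broken, so the configuration is retained.

Step 5
Reactants: 11 (2S,3S)-3-(methoxymethoxy)pent-4-en-2-yl 14-methylpentadecanoate
Product: 12 (2S,3R)-3-(methoxymethoxy)-4-oxopentan-2-yl 14-methylpentadecanoate
Conditions: Pd(Quinox)Cl2 (cat.; Quinox = 2-(4,5-dihydro-1,3-oxazol-2-yl)quinoline), AgSbF6 (cat.), aq. t-BuOOH, CH2Cl2, 0 °C to rt
Reagents that add atoms: tert-butyl hydroperoxide, CC(C)(C)OO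
Why: Peroxide-mediated Wacker-type oxidation; the bidentate ligand on cationic palladium should prevent the allylic oxygen from steering oxygen to the terminus, so the methyl ketone forms, and the near-neutral medium should spare the C3 stereocenter and the β-acyloxy group.

Step 6
Reactants: 12 (2S,3R)-3-(methoxymethoxy)-4-oxopentan-2-yl 14-methylpentadecanoate; 5 2-(1,3-oxazol-5-ylmethyl)-1,3-oxazole-4-carbaldehyde
Product: 15 (2S,3S,4S,6R)-4,6-dihydroxy-3-(methoxymethoxy)-6-[2-(1,3-oxazol-5-ylmethyl)-1,3-oxazol-4-yl]hexan-2-yl 14-methylpentadecanoate, via enol borinate 13 (not isolated), via boron aldolate 14 (not isolated)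
Conditions: (−)-Ipc2BCl [from (+)-α-pinene], Et3N, Et2O, 0 °C; 5, −78 to −20 °C; LiBH4, THF, −78 °C; then H2O2, MeOH, pH 7 buffer, 0 °C
Reagents that add atoms: none
Why: (−)-Ipc2BCl and Et3N enolise ketone 12 on its methyl side to enol borinate 13, which adds to the non-enolisable aldehyde 5 through a cyclic six-membered boron transition state, forging the C5–C6 bond and giving aldolate 14, in which boron bridges the new C6 oxygen and the C4 carbonyl. The closest known reaction type is the Ipc-boron aldol reaction of methyl ketones with in situ LiBH4 reduction of the boron aldolate (a Narasaka–Prasad-type 1,3-syn reduction). No ring of the product is closed; the six-membered B–O chelate is only a transient template. C6 (R) is set by the Ipc ligands from (+)-α-pinene, which steer methyl ketone enolates to the Re face of the aldehyde and should override the weak intrinsic bias of the α-alkoxy centre C3; C4 (S) is set by external hydride delivery to the chelate, 1,3-syn to C6, the same face that Cram-chelate control by the C3 MOM ether and Li+ favours (4-OH anti to 3-OMOM). The step needs regioselective enolisation (the unhindered CH3 against the hindered MOM-bearing C3–H), aldehyde-face selectivity (reagent control) and chemoselectivity: the non-basic boron enolate leaves the acidic CH2 between the oxazoles and the β-acyloxy group alone, and LiBH4 at −78 °C should reduce only the boron-activated ketone, not the ester.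

Step 7
Reactants: 15 (2S,3S,4S,6R)-4,6-dihydroxy-3-(methoxymethoxy)-6-[2-(1,3-oxazol-5-ylmethyl)-1,3-oxazol-4-yl]hexan-2-yl 14-methylpentadecanoate
Product: 16 (2S,3S,4S,6R)-3,4,6-trihydroxy-6-[2-(1,3-oxazol-5-ylmethyl)-1,3-oxazol-4-yl]hexan-2-yl 14-methylpentadecanoate
Conditions: ZnBr2 (excess), n-PrSH, CH2Cl2, 0 °C
Reagents that add atoms: none
Why: Lewis acid and thiol cleavage of the MOM acetal; the thiol captures the methoxymethyl cation so that no methylene acetal should form with the neighbouring hydroxyl, and the short, non-basic exposure should suppress acyl migration and leave ester, oxazoles and all four stereocenters untouched.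

**Compound list**

1 | 5-(chloromethyl)-1,3-oxazole | ClCc1cnco1 | starting material
2 | ethyl 2-chloro-1,3-oxazole-4-carboxylate | CCOC(=O)c1coc(Cl)n1 | starting material
3 | (1,3-oxazol-5-ylmethyl)zinc chloride | Cl[Zn]Cc1cnco1 | intermediate
4 | ethyl 2-(1,3-oxazol-5-ylmethyl)-1,3-oxazole-4-carboxylate | CCOC(=O)c1coc(Cc2cnco2)n1 | intermediate
5 | 2-(1,3-oxazol-5-ylmethyl)-1,3-oxazole-4-carbaldehyde | O=Cc1coc(Cc2cnco2)n1 | intermediate
6 | allyl methoxymethyl ether (3-(methoxymethoxy)prop-1-ene) | C=CCOCOC | starting material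
7 | acetaldehyde | CC=O | starting material
8 | [(Z)-3-(methoxymethoxy)prop-2-en-1-yl]diisopinocampheylborane, Ipc groups from (−)-α-pinene | COCO/C=C\CB([C@H]1C[C@H]2C[C@H](C2(C)C)[C@@H]1C)[C@H]1C[C@H]2C[C@H](C2(C)C)[C@@H]1C | intermediate
9 | (2S,3S)-3-(methoxymethoxy)pent-4-en-2-ol | O[C@@H](C)[C@@H](OCOC)C=C | intermediate
10 | 14-methylpentadecanoic acid | CC(C)CCCCCCCCCCCCC(=O)O | starting material
11 | (2S,3S)-3-(methoxymethoxy)pent-4-en-2-yl 14-methylpentadecanoate | CC(C)CCCCCCCCCCCCC(=O)O[C@@H](C)[C@@H](OCOC)C=C | intermediate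
12 | (2S,3R)-3-(methoxymethoxy)-4-oxopentan-2-yl 14-methylpentadecanoate | CC(C)CCCCCCCCCCCCC(=O)O[C@@H](C)[C@@H](OCOC)C(C)=O | intermediate
13 | (2S,3R)-4-[(diisopinocampheylboranyl)oxy]-3-(methoxymethoxy)pent-4-en-2-yl 14-methylpentadecanoate, Ipc groups from (+)-α-pinene | CC(C)CCCCCCCCCCCCC(=O)O[C@@H](C)[C@@H](OCOC)C(=C)OB([C@@H]1C[C@@H]2C[C@@H](C2(C)C)[C@H]1C)[C@@H]1C[C@@H]2C[C@@H](C2(C)C)[C@H]1C | intermediate
14 | (2S,3R,6R)-6-[(diisopinocampheylboranyl)oxy]-3-(methoxymethoxy)-4-oxo-6-[2-(1,3-oxazol-5-ylmethyl)-1,3-oxazol-4-yl]hexan-2-yl 14-methylpentadecanoate | CC(C)CCCCCCCCCCCCC(=O)O[C@@H](C)[C@@H](OCOC)C(=O)C[C@@H](OB([C@@H]1C[C@@H]2C[C@@H](C2(C)C)[C@H]1C)[C@@H]1C[C@@H]2C[C@@H](C2(C)C)[C@H]1C)c1coc(Cc2cnco2)n1 | intermediate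
15 | (2S,3S,4S,6R)-4,6-dihydroxy-3-(methoxymethoxy)-6-[2-(1,3-oxazol-5-ylmethyl)-1,3-oxazol-4-yl]hexan-2-yl 14-methylpentadecanoate | CC(C)CCCCCCCCCCCCC(=O)O[C@@H](C)[C@@H](OCOC)[C@@H](O)C[C@@H](O)c1coc(Cc2cnco2)n1 | intermediate
16 | (2S,3S,4S,6R)-3,4,6-trihydroxy-6-[2-(1,3-oxazol-5-ylmethyl)-1,3-oxazol-4-yl]hexan-2-yl 14-methylpentadecanoate | CC(C)CCCCCCCCCCCCC(=O)O[C@@H](C)[C@@H](O)[C@@H](O)C[C@@H](O)c1coc(Cc2cnco2)n1 | target

**Step count**

Total step count: 7.
Longest linear sequence: 5 steps (steps 3, 4, 5, 6, 7).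

**Steps most likely to fail**

1. Step 6. The aldol addition may show poor facial selectivity if the Ipc control is eroded by the α-alkoxy centre or by boron binding to the oxazole nitrogens, and hydride delivery to the aldolate may be incompletely 1,3-syn. The fallback sets out from 5 and 11 and comes back at 15. Aldehyde 5 is condensed with hydroxylamine (NH2OH·HCl, pyridine, EtOH) to 2-(1,3-oxazol-5-ylmethyl)-1,3-oxazole-4-carbaldehyde oxime F1. N-Chlorosuccinimide in DMF gives N-hydroxy-2-(1,3-oxazol-5-ylmethyl)-1,3-oxazole-4-carboximidoyl chloride F2, and slow addition of Et3N in the presence of alkene 11 releases 2-(1,3-oxazol-5-ylmethyl)-1,3-oxazole-4-carbonitrile oxide F3. Huisgen 1,3-dipolar cycloaddition across the terminal alkene gives the isoxazoline F4; the same C5–C6 bond is formed, and the ring oxygen should be delivered to C4 anti to the allylic MOM ether through the inside-alkoxy transition state. Hydrogenolysis of the N–O bond (Raney Ni, H2, B(OH)3, aq. MeOH) with hydrolysis of the imine gives the β-hydroxy ketone F5, with the carbonyl at C6. Narasaka–Prasad reduction (Et2BOMe, NaBH4, THF/MeOH, −78 °C) then sets C6 syn to C4 and gives 15.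

2. Step 7. During the late MOM cleavage the acyl group may migrate from O2 to the freed O3 or to O4, or the methoxymethyl cation may be captured by the neighbouring hydroxyl as a methylene acetal. The fallback sets out from 11 and comes back at 16. The MOM group is removed at the alkene stage (ZnBr2, n-PrSH, CH2Cl2, 0 °C), where a single hydroxyl is freed and any migrated isomer is easily separated, giving (2S,3S)-3-hydroxypent-4-en-2-yl 14-methylpentadecanoate F6. TESOTf and 2,6-lutidine give the triethylsilyl ether F7, and the Wacker oxidation of step 5 gives the silyloxy ketone F8. The aldol and reduction of step 6 with 5, through the enol borinate F9 and the boron aldolate F10, give the silyl-protected diol F11. HF·pyridine in THF/pyridine at 0 °C then frees 16 under mildly acidic, non-nucleophilic conditions.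

3. Step 5. Oxygen may be delivered to the terminal carbon under the influence of the allylic ether (aldehyde formation), the alkene may isomerise, or turnover may stall on the oxygen donors. The fallback sets out from 11 and comes back at 12. Mukaiyama hydration (Co(acac)2, PhSiH3, O2, THF), in which hydrogen-atom transfer gives the secondary radical regardless of the allylic oxygen, gives (2S,3S)-4-hydroxy-3-(methoxymethoxy)pentan-2-yl 14-methylpentadecanoate F12 as a mixture of C4 epimers. Dess–Martin periodinane (NaHCO3, CH2Cl2) oxidises both epimers to ketone 12.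

**Further compounds**

F1 | step 6 | 2-(1,3-oxazol-5-ylmethyl)-1,3-oxazole-4-carbaldehyde oxime | ON=Cc1coc(Cc2cnco2)n1
F2 | step 6 | N-hydroxy-2-(1,3-oxazol-5-ylmethyl)-1,3-oxazole-4-carboximidoyl chloride | ON=C(Cl)c1coc(Cc2cnco2)n1
F3 | step 6 | 2-(1,3-oxazol-5-ylmethyl)-1,3-oxazole-4-carbonitrile oxide | [O-][N+]#Cc1coc(Cc2cnco2)n1
F4 | step 6 | (1R,2S)-1-(methoxymethoxy)-1-{(5S)-3-[2-(1,3-oxazol-5-ylmethyl)-1,3-oxazol-4-yl]-4,5-dihydro-1,2-oxazol-5-yl}propan-2-yl 14-methylpentadecanoate | CC(C)CCCCCCCCCCCCC(=O)O[C@@H](C)[C@@H](OCOC)[C@@H]1CC(=NO1)c1coc(Cc2cnco2)n1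
F5 | step 6 | (2S,3S,4S)-4-hydroxy-3-(methoxymethoxy)-6-oxo-6-[2-(1,3-oxazol-5-ylmethyl)-1,3-oxazol-4-yl]hexan-2-yl 14-methylpentadecanoate | CC(C)CCCCCCCCCCCCC(=O)O[C@@H](C)[C@@H](OCOC)[C@@H](O)CC(=O)c1coc(Cc2cnco2)n1
F6 | step 7 | (2S,3S)-3-hydroxypent-4-en-2-yl 14-methylpentadecanoate | CC(C)CCCCCCCCCCCCC(=O)O[C@@H](C)[C@@H](O)C=C
F7 | step 7 | (2S,3S)-3-[(triethylsilyl)oxy]pent-4-en-2-yl 14-methylpentadecanoate | CC(C)CCCCCCCCCCCCC(=O)O[C@@H](C)[C@@H](O[Si](CC)(CC)CC)C=C
F8 | step 7 | (2S,3R)-4-oxo-3-[(triethylsilyl)oxy]pentan-2-yl 14-methylpentadecanoate | CC(C)CCCCCCCCCCCCC(=O)O[C@@H](C)[C@@H](O[Si](CC)(CC)CC)C(C)=O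
F9 | step 7 | (2S,3R)-4-[(diisopinocampheylboranyl)oxy]-3-[(triethylsilyl)oxy]pent-4-en-2-yl 14-methylpentadecanoate | CC(C)CCCCCCCCCCCCC(=O)O[C@@H](C)[C@@H](O[Si](CC)(CC)CC)C(=C)OB([C@@H]1C[C@@H]2C[C@@H](C2(C)C)[C@H]1C)[C@@H]1C[C@@H]2C[C@@H](C2(C)C)[C@H]1C
F10 | step 7 | (2S,3R,6R)-6-[(diisopinocampheylboranyl)oxy]-4-oxo-6-[2-(1,3-oxazol-5-ylmethyl)-1,3-oxazol-4-yl]-3-[(triethylsilyl)oxy]hexan-2-yl 14-methylpentadecanoate | CC(C)CCCCCCCCCCCCC(=O)O[C@@H](C)[C@@H](O[Si](CC)(CC)CC)C(=O)C[C@@H](OB([C@@H]1C[C@@H]2C[C@@H](C2(C)C)[C@H]1C)[C@@H]1C[C@@H]2C[C@@H](C2(C)C)[C@H]1C)c1coc(Cc2cnco2)n1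
F11 | step 7 | (2S,3S,4S,6R)-4,6-dihydroxy-6-[2-(1,3-oxazol-5-ylmethyl)-1,3-oxazol-4-yl]-3-[(triethylsilyl)oxy]hexan-2-yl 14-methylpentadecanoate | CC(C)CCCCCCCCCCCCC(=O)O[C@@H](C)[C@@H](O[Si](CC)(CC)CC)[C@@H](O)C[C@@H](O)c1coc(Cc2cnco2)n1
F12 | step 5 | (2S,3S)-4-hydroxy-3-(methoxymethoxy)pentan-2-yl 14-methylpentadecanoate (both C4 epimers) | CC(C)CCCCCCCCCCCCC(=O)O[C@@H](C)[C@@H](OCOC)C(C)O
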